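(The numbers of this flask are assumed; the flask was simulated.)

At early times neither flask holds any Z, since X is what is charged, and J has to turn X into Z before Q or D can react.

| flask | Q | J | X | D | temperature | time |
|---|---|---|---|---|---|---|
| Friday's | 0.10 M | 0.0600 M | 16 mM | 0.10 M | 100 °C | 30 s |
| Sunday's | 0.10 M | 0.0600 M | 16 mM | 0.10 M | 130 °C | 30 s |
    J + Z + Q → Z + L (k1 = 120 L² mol⁻² s⁻¹, Ea1 = 44.0 kJ mol⁻¹)
    J + Z + D → Z + E (k2 = 13 L² mol⁻² s⁻¹, Ea2 = 51.0 kJ mol⁻¹)
    L ⇌ E (k3 = 0.12 s⁻¹, Ea3 = 99.0 kJ mol⁻¹)
    J + X → Z + G (k4 = 0.78 L mol⁻¹ s⁻¹, Ea4 = 53.0 kJ mol⁻¹)
    (constants at 100 °C)
- Z is single-handed; Q and D are mirror images of each other, charged as a racemate, each of them at the stated concentration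
- constants are those at 100 °C; use the activation energies for any other temperature
- the best flask by amount of L, in percent of the Q and D together charged; "all alike" if 1.5 percentage points covers them all (Friday's / Sunday's / all alike)
- amount of L at the end, in percent of the Q and D together charged, Friday's
- amount of L at the end, in percent of the Q and D together charged, Sunday's

Every turn of the catalyst spends one J, and so does every activation of X, and the 0.0600 M of J charged is less than the 0.10 M of Q alone, so J is the limiting reagent as charged, and J's budget is where I would reckon. On Friday's, L and E relax towards each other with a half-life of 2.89 s, shorter than the 30 s run, and on Sunday's that step runs 11 times faster, so I expect L to hold about half of the product in both flasks, whichever enantiomer made it.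

That gives you the J share, an estimate rather than a bound: half the J charged taken as a share of the Q and D together charged: 15.0%. If J is used up and all of X is activated, 11.0% remains. My reckoning stops at these two estimates, whose difference of 4 percentage points is wider than the 1.5 points margin, so it can't choose between the flasks.

The forecast says all alike, with 11.5% for Friday's and 12.6% for Sunday's: “Total product is capped by J, part of which is spent forming Z”.

The simulation gives 11.5% for Friday's and 12.7% for Sunday's, a gap smaller than the margin, so the answer is all alike, as forecast.

Take from the J share the J that went to G, 0.00929 M at the end of Sunday's, where J is down to 0.101%, and you get 12.7% for Sunday's. The neighbour is Friday's flask with 0.036 M of J, and its J share is 9.00%. Subtract its 0.00599 M of G and the 18.6% of its J still unused at 30.0 s, and 5.83% remains, which lies between the neighbour's E at 5.36% and its L at 6.29%.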